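## Structural features

The target contains three aryl rings and three oxygen heterocycles. Ring A (4‑hydroxy‑3‑methoxyphenyl) sits on C2 of a 2,3‑dihydrobenzofuran (ring B = benzo ring with 7‑OMe, ring C = dihydrofuran with 3‑CH2OH), and C5 of ring B is bonded to C2 of a 3,7‑dioxabicyclo[3.3.0]octane (ring D: C1–C2–O3–C4–C5; ring E: C1–C8–O7–C6–C5) whose C6 carries ring F (4‑hydroxy‑3,5‑dimethoxyphenyl). There are six stereocentres in two clusters: C2 and C3 of ring C are adjacent and cis (2S,3S), and C2, C1, C5 and C6 of the bicycle form an unbroken chain (1R,2S,5R,6S) with a cis ring fusion and both aryl groups exo. Ring B separates the clusters, so neither can control the other and each has to be set in the absolute sense. The sensitive sites are the three benzylic C–O bonds (C2–O1 of ring C, C2–O3 of ring D, C6–O7 of ring E), each para to an oxygen donor and so prone to acid ionisation (epimerisation) and to hydrogenolysis; the two phenols; and the cis arrangement on ring C, which is the less stable one and epimerises at C3 whenever C3 bears a carbonyl group. The real difficulty is the unsymmetrical bicycle: its two aryl groups differ, so dimerisation logic is excluded, and four contiguous centres must be fixed relative to a remote pair. The key step exploits ring D, whose C2–O3–C4 segment is an ArCH–O–CH2 unit spanning the bridgeheads C1 and C5, the imprint of a carbonyl ylide on an alkene; the alkene is the C=C of a butenolide whose lactone carbonyl becomes C8 and whose acetal carbon becomes C6 at the aldehyde oxidation level. A check of the descriptors (cis ring C, exo/exo bicycle, anti addition to the (5S)‑butenolide leading to 1R,5R in the target) found the structural plan consistent; the changes made concern the protecting groups and the way the ylide precursor is reached.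

## Logic of the disconnections

25 ⇒ 23 (through 24). The C6–O7 bond of ring E is cut. It is a benzylic ether para to the free phenol of ring F, so it can form by 5‑exo capture of a quinone methide by the C8 hydroxyl. This removes ring E and the C6 stereocentre, which therefore need not be controlled earlier. The forward step must close with the aryl group exo and under conditions too mild to ionise the other two benzylic ethers.

23 ⇒ 22. No skeletal bond is cut; the C8 alcohol goes back to a lactone carbonyl and three hydroxyls go back to pivalates. One hydride operation then does the reduction and the whole deprotection, so no separate deprotection step, and in particular no hydrogenolysis next to three benzylic C–O bonds, is needed. The demand is complete cleavage of three hindered esters without reduction of a benzylic C–O bond.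

22 ⇒ 17 + 19 (through 20 and 21). The C6–aryl bond to ring F is cut, giving an aldehyde at C6 (masked in 17 as a lactol) and an aryl nucleophile. Ring F is removed as a simple bromide. The forward step must favour the aldehyde over three pivalates; the configuration formed at C6 is irrelevant because the last step resets it.

17 ⇒ 16. The C6–OH bond goes back to the C6–O‑menthyl acetal. The acetal is both the masked aldehyde and the element that fixes the absolute configuration of C1 and C5. The forward hydrolysis must not ionise the C2–O3 bond of ring D; the acyl group on the ring A oxygen is there to keep ring C out of this problem.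

16 ⇒ 13 + 14 (through 15). The C1–C2 and C4–C5 bonds of ring D are cut, the strategic disconnection. It removes one ring and three stereocentres and divides the molecule into an aldehyde‑derived half and a commercial chiral butenolide. The forward cycloaddition needs regiocontrol (CH2 terminus to the β‑carbon), facial control (anti to the menthyloxy group) and an exo orientation of the aryl group.

13 ⇒ 12 ⇒ 11 ⇒ 10. The C–Cl bond of 13 goes back to a C–O bond of the acetal 12; the two pivalates go back to the hydroxyls of 11; the CH2OH of 11 goes back to the ester of 10. Three design decisions lie here: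
- The labile α‑chloro ether is made only at the moment of use, from an acetal that can be stored and purified.
- The acetal is installed early and serves as the aldehyde protecting group throughout.
- The ring A oxygen is acylated, not benzylated. The pivalate attenuates the donor that would otherwise labilise C2–O1 of ring C in the acidic steps, and it is removed by the hydride step that is needed anyway.

10 ⇒ 9. The C2–C3 bond of ring C is cut to a diazo ester: a carbene inserts into the benzylic O–CH2 bond. Both stereocentres of ring C then arise from an achiral aryl benzyl ether. The demand is cis and enantioselectivity by catalyst control, and a reduction of the ester (step 7) that is faster than epimerisation at C3.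

9 ⇒ 7 + 8. The bond between ring B and the diazo carbon is cut, an aryl iodide coupling with a diazoacetate that keeps the diazo group. This saves the homologation of a benzaldehyde to an arylacetic ester. The demand is tolerance of an ortho‑alkoxy, electron‑rich iodide.

7 ⇒ 5 + 6 and 5 ⇒ 3 + 4. The two acetal C–O bonds and the aryl–O–CH2 ether bond are cut. This leads to a commercial iodophenol aldehyde whose substituents already map onto O1, C3a, C5 and C7 of the dihydrobenzofuran, and to a benzylic alcohol. The etherification must tolerate a doubly ortho‑substituted phenol.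

3 ⇒ 2 ⇒ 1 and 19 ⇒ 18. Acyl C–O bonds and one carbonyl reduction lead to commercial phenols.

## Other disconnections considered

Alternative 1: Both rings of the bicycle are cut at once, at C1–C5 and C2–O3. This leads back to the acyclic epoxy ether A2, in which the future C6 carbinol carbon carries ring F and an oxiranyl group and is etherified with an (E)‑3‑arylallyl group whose aryl is the dihydrobenzofuran.
- Forward step: Cp2TiCl (trivalent titanium, from Cp2TiCl2 and zinc) would open the epoxide homolytically to the C5 radical. This cyclises 5‑exo‑trig onto the styrenyl double bond (ring E). The benzylic C2 position would then be activated with iodine and closed onto the titanium alkoxide at O3 (ring D), giving A1.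
- In favour: one operation would make two rings and three stereocentres; the two aryl halves are joined by a plain Williamson etherification; ring F needs no organometallic step. After the key step only deprotection remains, so on step economy after the key step this plan is the better one.
- Against it here: the allyl ether half of A2 needs a three‑carbon side chain on ring B, that is, a homologation starting from the same aldehyde level that the chosen route reaches. The absolute configuration of the bicycle would rest on the single C6 carbinol centre relayed through a radical transition state, a weaker relay than anti addition to a 5‑alkoxybutenolide. C2 would be set in a cation‑like closure, in the presence of iodine and next to the ionisable C2–O1 bond of ring C. A1 carries two benzyl ethers whose hydrogenolysis would have to spare three benzylic C–O bonds.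
- Comparison: both plans need the same dihydrobenzofuran building block and both finish one aryl‑bearing centre by a benzylic cation closure; on these points they are equal. Mechanistically the chosen plan fixes C1 and C5 by auxiliary‑controlled cycloaddition and avoids stoichiometric titanium.

Alternative 2: This cut concerns ring C, not the bicycle. The O1–C2 bond is disconnected to the phenol alcohol A4, a protected syn aldol product.
- Forward step: an intramolecular Mitsunobu etherification in which the ring B phenol displaces the activated C2 hydroxyl with inversion, giving the cis ring of A3.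
- In favour: both stereocentres would come from an auxiliary‑controlled syn aldol reaction of well‑calibrated sense, and no diazo compound or rhodium catalyst is needed. On safety at scale and on predictability of the absolute configuration this plan is the better one. The tosylate on ring A slows ionisation so that the displacement can stay SN2, and the bromide of A3 is a handle for the C5 formyl group.
- Against it here: more steps for the same fragment (auxiliary attachment, aldol, reductive removal, selective silylation, phenol release, cyclisation, formylation) against four here (steps 3 to 6). A benzylic Mitsunobu displacement can leak through an SN1 path, which would give the trans ring. Removal of the tosylate at the end needs conditions that the cis ring may not tolerate. The furofuran problem is left untouched, so this is a replacement for steps 3 to 8, not for the key step.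
- Comparison: both plans deliver the same kind of intermediate, a cis 5‑functionalised dihydrobenzofuran, and A3 could feed the same ylide chemistry; at the level of the key step they are equal. The chosen C–H insertion is shorter and catalytic; the aldol route is longer but rests on better calibrated stereocontrol.

Alternative 3: Ring E is cut at C6–O7 together with a C1–C6 bond, leading back to the donor–acceptor cyclopropane A6.
- Forward step: a Lewis acid on the lactone carbonyl would break C1–C6 heterolytically, the hydroxymethyl oxygen would capture the benzylic cation at C6, and protonation of the enolate at C1 would give the cis‑fused furofuranone A5 with ring F exo.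
- In favour: A6 should be reachable in few steps by catalytic asymmetric intramolecular cyclopropanation; no auxiliary has to be hydrolysed; the opening is stereoconvergent at C6. The costly dihydrobenzofuran would enter last, so on convergence this plan is the better one.
- Against it here: the carbonyl of A5 is C2, so the dihydrobenzofuran must be attached by adding an aryl metal (for example lithiated A3) to the lactone and reducing the hemiketal. Hydride delivery to the bicyclic oxocarbenium ion from the convex face would place the aryl group endo, the wrong C2 epimer. The detour through a lactol, aryl addition and cation closure costs about as many steps as steps 11 to 15 here. The aryl metal carries a base‑sensitive cis ring.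
- Comparison: the plans mirror each other. Here the complex aryl group is installed with control in the cycloaddition and the simple one by addition to an aldehyde; there it is the reverse. The number of operations on the bicycle is comparable (equal), while the chosen plan puts the stereochemically safer bond formation on the valuable fragment.

Key step: step 10

Assumptions and abbreviations
- The sense of induction in step 6 is assigned by analogy: with 2‑(benzyloxy)aryl diazoacetates the (S)‑ligand series of phthalimido‑tert‑leucinate dirhodium catalysts is taken to lead to the (2R) ring, so the (R)‑ligand catalyst is specified; the antipodal catalyst would be used should the sense be opposite for this substrate.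
- 17 is written as the cyclic lactol; it is the ring–chain tautomer of the cis aldehyde acid and reacts through the open form.
- The ethyl ester is used because ethyl diazoacetate is the commercial reagent; the ester alkyl group is lost in step 7.
- Piv = 2,2‑dimethylpropanoyl. ArP = (2S,3S)‑7‑methoxy‑2‑[3‑methoxy‑4‑(pivaloyloxy)phenyl]‑3‑[(pivaloyloxy)methyl]‑2,3‑dihydro‑1‑benzofuran‑5‑yl. ArH = (2S,3S)‑3‑(hydroxymethyl)‑2‑(4‑hydroxy‑3‑methoxyphenyl)‑7‑methoxy‑2,3‑dihydro‑1‑benzofuran‑5‑yl. SyrP = 3,5‑dimethoxy‑4‑(pivaloyloxy)phenyl.

## Steps

Step 1
Reactants: 1 vanillin (4‑hydroxy‑3‑methoxybenzaldehyde)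
Product: 2 4‑formyl‑2‑methoxyphenyl pivalate
Conditions: PivCl, Et3N, DMAP (cat.), CH2Cl2, 0 °C to rt
Reagents that add atoms: pivaloyl chloride, CC(C)(C)C(=O)Cl
Why: Esterification of the phenol (nucleophilic acyl substitution); the pivalate masks the phenol and lowers the donor strength of the ring A oxygen, which later stabilises the benzylic positions towards acid.

Step 2
Reactants: 2 4‑formyl‑2‑methoxyphenyl pivalate
Product: 3 4‑(hydroxymethyl)‑2‑methoxyphenyl pivalate
Conditions: NaBH4, THF–MeOH, 0 °C
Reagents that add atoms: none
Why: Chemoselective borohydride reduction of the aldehyde; a hindered aryl ester should be inert to NaBH4 at 0 °C.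

Step 3
Reactants: 3 4‑(hydroxymethyl)‑2‑methoxyphenyl pivalate; 4 5‑iodovanillin (4‑hydroxy‑3‑iodo‑5‑methoxybenzaldehyde)
Product: 5 4‑[(4‑formyl‑2‑iodo‑6‑methoxyphenoxy)methyl]‑2‑methoxyphenyl pivalate
Conditions: PPh3, DIAD, THF, 0 °C to rt
Reagents that add atoms: none
Why: Mitsunobu etherification; the acidic para‑formyl phenol 4 is a good pronucleophile and displaces the primary benzylic oxyphosphonium ion, so no labile benzyl halide has to be handled.

Step 4
Reactants: 5 4‑[(4‑formyl‑2‑iodo‑6‑methoxyphenoxy)methyl]‑2‑methoxyphenyl pivalate; 6 (trimethylsilyl)methanol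
Product: 7 4‑[(4‑{bis[(trimethylsilyl)methoxy]methyl}‑2‑iodo‑6‑methoxyphenoxy)methyl]‑2‑methoxyphenyl pivalate
Conditions: 6 (3 equiv), TsOH·H2O (2 mol%), cyclohexane, reflux, water separator; Et3N quench
Reagents that add atoms: none
Why: Acid‑catalysed acetalisation driven by azeotropic removal of water; the acetal protects the aldehyde through steps 5 to 8 and is at the same time the storable precursor of the α‑chloro ether.

Step 5
Reactants: 7 the bis(silylmethyl) acetal iodide; 8 ethyl diazoacetate
Product: 9 ethyl 2‑diazo‑2‑[5‑{bis[(trimethylsilyl)methoxy]methyl}‑3‑methoxy‑2‑({3‑methoxy‑4‑(pivaloyloxy)phenyl}methoxy)phenyl]acetate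
Conditions: Pd(PPh3)4 (5 mol%), Ag2CO3 (0.5 equiv), Et3N, toluene, rt
Reagents that add atoms: none
Why: Cross‑coupling of an aryl iodide with the C–H bond of a diazoacetate under zerovalent palladium catalysis (oxidative addition, silver‑assisted palladation of the diazo carbon, reductive elimination) with retention of the diazo group; it gives the aryldiazoacetate in one step.

Step 6
Reactants: 9 the aryldiazoacetate
Product: 10 ethyl (2S,3R)‑5‑{bis[(trimethylsilyl)methoxy]methyl}‑7‑methoxy‑2‑[3‑methoxy‑4‑(pivaloyloxy)phenyl]‑2,3‑dihydro‑1‑benzofuran‑3‑carboxylate (cis)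
Conditions: Rh2(R‑PTTL)4 (dirhodium tetrakis[N‑phthaloyl‑(R)‑tert‑leucinate], 1 mol%), toluene, −60 °C
Reagents that add atoms: none
Why: Intramolecular 1,5 C–H insertion of the divalent rhodium carbene into the benzylic O–CH2 bond closes ring C (C2–C3); the phthalimido ligand wall should enforce the kinetic cis product and, in the (R) series, the (2S,3R) enantiomer, and the low temperature preserves the cis ester.

Step 7
Reactants: 10 the cis ester
Product: 11 4‑[(2S,3S)‑5‑{bis[(trimethylsilyl)methoxy]methyl}‑3‑(hydroxymethyl)‑7‑methoxy‑2,3‑dihydro‑1‑benzofuran‑2‑yl]‑2‑methoxyphenol (cis)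
Conditions: LiAlH4 (3 equiv), THF, −20 to 0 °C; aq. potassium sodium tartrate
Reagents that add atoms: none
Why: LiAlH4 reduction of the ester to the primary alcohol at low temperature should outrun enolisation at C3, so the cis relationship is kept (the change of the C3 descriptor is a priority effect only); the aryl pivalate is cleaved in the same operation and the acetal is untouched.

Step 8
Reactants: 11 the phenol alcohol
Product: 12 [(2S,3S)‑5‑{bis[(trimethylsilyl)methoxy]methyl}‑7‑methoxy‑2‑[3‑methoxy‑4‑(pivaloyloxy)phenyl]‑2,3‑dihydro‑1‑benzofuran‑3‑yl]methyl pivalate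
Conditions: PivCl (2.5 equiv), Et3N, DMAP (cat.), CH2Cl2, 0 °C to rt
Reagents that add atoms: pivaloyl chloride, CC(C)(C)C(=O)Cl
Why: Acylation of both hydroxyls under basic conditions that leave the acetal alone; pivalates should resist fluoride, dilute aqueous acid and a Grignard reagent at low temperature, are removed together in step 14, and the aryl pivalate keeps the C2–O1 bond of ring C from ionising.

Step 9
Reactants: 12 the bis‑pivalate acetal
Product: 13 [(2S,3S)‑5‑{chloro[(trimethylsilyl)methoxy]methyl}‑7‑methoxy‑2‑[3‑methoxy‑4‑(pivaloyloxy)phenyl]‑2,3‑dihydro‑1‑benzofuran‑3‑yl]methyl pivalate (both epimers at the chloro carbon; concentrated and used at once)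
Conditions: AcCl (1.05 equiv), ZnBr2 (0.1 mol%), CH2Cl2, 0 °C; volatiles removed in vacuo
Reagents that add atoms: acetyl chloride, CC(=O)Cl
Why: Exchange of one alkoxy group of an acetal for chloride by an acyl chloride under zinc halide catalysis, a standard synthesis of α‑chloro ethers; the only by‑product is a volatile ester, and the para‑oxygenated α‑chloro ether is not stored because it ionises readily.

Step 10
Reactants: 13 the α‑chloro (trimethylsilyl)methyl ether; 14 (5S)‑5‑[(1S,2R,5S)‑menthyloxy]furan‑2(5H)‑one
Product: 16 (1S,2S,5R,6S)‑2‑ArP‑6‑[(1S,2R,5S)‑menthyloxy]‑3,7‑dioxabicyclo[3.3.0]octan‑8‑one, via carbonyl ylide 15 (not isolated)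
Conditions: CsF (3 equiv, dried), 14 (2 equiv), MeCN, 0 °C to rt, slow addition of 13
Reagents that add atoms: none
Why: Fluoride attacks silicon and chloride leaves from the benzylic carbon (1,3‑elimination), giving the non‑stabilised carbonyl ylide 15, a three‑atom dipole with four π electrons. It adds to the electron‑poor C=C of 14 in a concerted, suprafacial [3+2] cycloaddition that closes ring D by forming C4–C5 and C1–C2 together; the closest known reaction type is the fluoride‑triggered cycloaddition of silylmethyl‑derived carbonyl ylides to acrylates, maleates and maleimides, together with the addition of silylmethylamine‑derived azomethine ylides to 5‑alkoxyfuranones. Regiochemistry: the para oxygen O1 of ring B stabilises positive charge at the benzylic terminus, so the CH2 terminus carries the larger HOMO coefficient and bonds to the β‑carbon of the enoate (future C5), the benzylic carbon to the α‑carbon (future C1). C1 and C5: their cis relationship follows from the cis alkene of the ring, and their absolute configuration from approach of the dipole to the face of 14 anti to the menthyloxy group on the neighbouring acetal carbon (future C6), the substrate control that governs other dipolar additions to this butenolide. C2: in the exo transition state the aryl group of the extended ylide points away from the lactone, which places it trans to C8 on the convex face. The step thus needs facial selectivity (secured by the acetal substituent), regioselectivity (secured by the polarity of 15, matched to the enoate) and exo selectivity (steric, the least secure of the three). The pivalates, the benzylic ethers and the cis ring C should be inert to CsF in MeCN at room temperature.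

Step 11
Reactants: 16 the cycloadduct
Product: 17 (1S,2S,5R)‑2‑ArP‑6‑hydroxy‑3,7‑dioxabicyclo[3.3.0]octan‑8‑one (lactol acid, mixture of C6 anomers)
Conditions: 2 M aq. HCl–THF (1:3), 45 °C
Reagents that add atoms: water, O
Why: Acid‑catalysed hydrolysis of the acylal‑type acetal (pseudo‑ester) releases menthol and the lactol acid; dilute aqueous acid is chosen because the acylated ring A keeps ring C intact and pivalates do not hydrolyse under these conditions.

Step 12
Reactants: 18 4‑bromo‑2,6‑dimethoxyphenol
Product: 19 4‑bromo‑2,6‑dimethoxyphenyl pivalate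
Conditions: PivCl, Et3N, DMAP (cat.), CH2Cl2, 0 °C to rt
Reagents that add atoms: pivaloyl chloride, CC(C)(C)C(=O)Cl
Why: Esterification; the pivalate flanked by two methoxy groups is hindered enough to survive in a Grignard reagent and makes the C6 carbinol of 21 and 22 resistant to ionisation until it is removed.

Step 13
Reactants: 17 the lactol acid; 19 4‑bromo‑2,6‑dimethoxyphenyl pivalate
Product: 22 (1S,2S,5R)‑2‑ArP‑6‑SyrP‑3,7‑dioxabicyclo[3.3.0]octan‑8‑one as a mixture of C6 epimers, via arylmagnesium bromide 20 (not isolated), via hydroxy acid 21 (not isolated)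
Conditions: 19 (2.4 equiv), Mg, LiCl, THF, 0 °C to rt; then 17, THF, −78 to −30 °C; aq. citric acid; PPTS (cat.), toluene, 40 °C
Reagents that add atoms: none
Why: LiCl‑promoted magnesium insertion gives the ester‑bearing Grignard reagent; the first equivalent deprotonates the lactol and opens it to the aldehyde carboxylate, the second adds to the aldehyde (Grignard addition to a pseudo‑acid), and the γ‑hydroxy acid lactonises after acidification; C6 forms without control, which is acceptable because step 15 resets it.

Step 14
Reactants: 22 the lactone
Product: 23 4‑{(2S,3S)‑3‑(hydroxymethyl)‑5‑[(2S,3R,4R)‑3‑(hydroxymethyl)‑4‑{hydroxy(4‑hydroxy‑3,5‑dimethoxyphenyl)methyl}oxolan‑2‑yl]‑7‑methoxy‑2,3‑dihydro‑1‑benzofuran‑2‑yl}‑2‑methoxyphenol (both carbinol epimers)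
Conditions: LiAlH4 (8 equiv), THF, 0 °C to rt; aq. potassium sodium tartrate, pH 7 buffer
Reagents that add atoms: none
Why: LiAlH4 reduces the lactone to the 1,4‑diol and cleaves all three pivalates in one operation, so no separate deprotection is needed and the phenol of ring F is freed exactly when its donor strength is wanted.

Step 15
Reactants: 23 the pentaol
Product: 25 4‑[(2S,3S)‑5‑[(1R,2S,5R,6S)‑6‑(4‑hydroxy‑3,5‑dimethoxyphenyl)‑3,7‑dioxabicyclo[3.3.0]octan‑2‑yl]‑3‑(hydroxymethyl)‑7‑methoxy‑2,3‑dihydro‑1‑benzofuran‑2‑yl]‑2‑methoxyphenol (target), via quinone methide 24 (not isolated)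
Conditions: camphorsulfonic acid (5 mol%), THF–CH2Cl2 (1:4), 0 °C; NaHCO3 quench
Reagents that add atoms: none
Why: Acid‑catalysed dehydration of the para‑hydroxybenzylic alcohol to the quinone methide (reacting as its O‑protonated form, the benzylic cation) and 5‑exo‑trig capture by the C8 hydroxyl forms C6–O7 and ring E; the cis fusion is dictated by the cis substituents on C1 and C5, and closure through the rotamer that keeps ring F away from the concave face should place the aryl group exo from either carbinol epimer.

## Compound list

1 | vanillin | COc1cc(C=O)ccc1O | starting material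
2 | 4‑formyl‑2‑methoxyphenyl pivalate | COc1cc(C=O)ccc1OC(=O)C(C)(C)C | intermediate
3 | 4‑(hydroxymethyl)‑2‑methoxyphenyl pivalate | COc1cc(CO)ccc1OC(=O)C(C)(C)C | intermediate
4 | 5‑iodovanillin | COc1cc(C=O)cc(I)c1O | starting material
5 | 4‑[(4‑formyl‑2‑iodo‑6‑methoxyphenoxy)methyl]‑2‑methoxyphenyl pivalate | COc1cc(COc2c(I)cc(C=O)cc2OC)ccc1OC(=O)C(C)(C)C | intermediate
6 | (trimethylsilyl)methanol | C[Si](C)(C)CO | starting material
7 | bis[(trimethylsilyl)methyl] acetal of 5 | COc1cc(COc2c(I)cc(C(OC[Si](C)(C)C)OC[Si](C)(C)C)cc2OC)ccc1OC(=O)C(C)(C)C | intermediate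
8 | ethyl diazoacetate | CCOC(=O)C=[N+]=[N-] | starting material
9 | ethyl aryldiazoacetate | COc1cc(COc2c(C(=[N+]=[N-])C(=O)OCC)cc(C(OC[Si](C)(C)C)OC[Si](C)(C)C)cc2OC)ccc1OC(=O)C(C)(C)C | intermediate
10 | ethyl (2S,3R)‑cis‑dihydrobenzofuran‑3‑carboxylate | COc1cc([C@H]2Oc3c(OC)cc(C(OC[Si](C)(C)C)OC[Si](C)(C)C)cc3[C@H]2C(=O)OCC)ccc1OC(=O)C(C)(C)C | intermediate
11 | (2S,3S)‑cis phenol alcohol | COc1cc([C@H]2Oc3c(OC)cc(C(OC[Si](C)(C)C)OC[Si](C)(C)C)cc3[C@H]2CO)ccc1O | intermediate
12 | (2S,3S)‑cis bis‑pivalate acetal | COc1cc([C@H]2Oc3c(OC)cc(C(OC[Si](C)(C)C)OC[Si](C)(C)C)cc3[C@H]2COC(=O)C(C)(C)C)ccc1OC(=O)C(C)(C)C | intermediate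
13 | α‑chlorobenzyl (trimethylsilyl)methyl ether, both epimers at the chloro carbon | COc1cc([C@H]2Oc3c(OC)cc(C(Cl)OC[Si](C)(C)C)cc3[C@H]2COC(=O)C(C)(C)C)ccc1OC(=O)C(C)(C)C | intermediate
14 | (5S)‑5‑[(1S,2R,5S)‑menthyloxy]furan‑2(5H)‑one | O=C1C=C[C@@H](O[C@H]2C[C@@H](C)CC[C@@H]2C(C)C)O1 | starting material
15 | carbonyl ylide ArP–CH=O(+)–CH2(−) | COc1cc([C@H]2Oc3c(OC)cc(C=[O+][CH2-])cc3[C@H]2COC(=O)C(C)(C)C)ccc1OC(=O)C(C)(C)C | intermediate (not isolated)
16 | (1S,2S,5R,6S)‑2‑ArP‑6‑menthyloxy‑3,7‑dioxabicyclo[3.3.0]octan‑8‑one | COc1cc([C@H]2Oc3c(OC)cc([C@H]4OC[C@H]5[C@@H]4C(=O)O[C@@H]5O[C@H]4C[C@@H](C)CC[C@@H]4C(C)C)cc3[C@H]2COC(=O)C(C)(C)C)ccc1OC(=O)C(C)(C)C | intermediate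
17 | (1S,2S,5R)‑2‑ArP‑6‑hydroxy‑3,7‑dioxabicyclo[3.3.0]octan‑8‑one, C6 anomers | COc1cc([C@H]2Oc3c(OC)cc([C@H]4OC[C@H]5[C@@H]4C(=O)OC5O)cc3[C@H]2COC(=O)C(C)(C)C)ccc1OC(=O)C(C)(C)C | intermediate
18 | 4‑bromo‑2,6‑dimethoxyphenol | COc1cc(Br)cc(OC)c1O | starting material
19 | 4‑bromo‑2,6‑dimethoxyphenyl pivalate | COc1cc(Br)cc(OC)c1OC(=O)C(C)(C)C | intermediate
20 | [3,5‑dimethoxy‑4‑(pivaloyloxy)phenyl]magnesium bromide | COc1cc([Mg]Br)cc(OC)c1OC(=O)C(C)(C)C | intermediate (not isolated)
21 | (2S,3S,4R)‑2‑ArP‑4‑[hydroxy(SyrP)methyl]oxolane‑3‑carboxylic acid, carbinol epimers | COc1cc([C@H]2Oc3c(OC)cc([C@H]4OC[C@H](C(O)c5cc(OC)c(OC(=O)C(C)(C)C)c(OC)c5)[C@@H]4C(=O)O)cc3[C@H]2COC(=O)C(C)(C)C)ccc1OC(=O)C(C)(C)C | intermediate (not isolated)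
22 | (1S,2S,5R)‑2‑ArP‑6‑SyrP‑3,7‑dioxabicyclo[3.3.0]octan‑8‑one, C6 epimers | COc1cc([C@H]2Oc3c(OC)cc([C@H]4OC[C@H]5[C@@H]4C(=O)OC5c4cc(OC)c(OC(=O)C(C)(C)C)c(OC)c4)cc3[C@H]2COC(=O)C(C)(C)C)ccc1OC(=O)C(C)(C)C | intermediate
23 | pentaol: (2S,3R,4R)‑2‑ArH‑3‑(hydroxymethyl)‑4‑[hydroxy(4‑hydroxy‑3,5‑dimethoxyphenyl)methyl]oxolane, carbinol epimers | COc1cc([C@H]2Oc3c(OC)cc([C@H]4OC[C@H](C(O)c5cc(OC)c(O)c(OC)c5)[C@@H]4CO)cc3[C@H]2CO)ccc1O | intermediate
24 | quinone methide from 23 by loss of water (oxolane configuration as in 23) | COc1cc([C@H]2Oc3c(OC)cc([C@H]4OC[C@H](C=C5C=C(OC)C(=O)C(OC)=C5)[C@@H]4CO)cc3[C@H]2CO)ccc1O | intermediate (not isolated)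
25 | CNP0126146.1, (2S,3S)‑dihydrobenzofuran bearing the (1R,2S,5R,6S)‑furofuran | COc1cc([C@H]2Oc3c(OC)cc([C@H]4OC[C@H]5[C@@H]4CO[C@@H]5c4cc(OC)c(O)c(OC)c4)cc3[C@H]2CO)ccc1O | target

## Step count and least certain steps

Total: 15 steps. Longest linear sequence: 14 steps (steps 1 to 11 and 13 to 15, from 1); step 12 is a one‑step side branch from 18.

Step 10 (key step).
- What may go wrong: ionisation and decomposition of the labile α‑chloro ether before fluoride reaches silicon; collapse of the ylide (ring closure to an epoxide, dimerisation) in competition with addition to a β‑alkoxy butenolide of only moderate reactivity; erosion of regioselectivity; endo approach, which would put the aryl group on the concave face at C2.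
- Fallback (sets out from 12, returns at 16): mild hydrolysis of the acetal (PPTS, acetone–water) would give the bis‑pivalate aldehyde F1. Slow addition of allyl diazoacetate to F1 and 14 with Rh2(OAc)4 would generate an ester‑stabilised carbonyl ylide by the known three‑component route (aldehyde, diazo ester, electron‑poor alkene); its ester‑bearing carbon is the nucleophilic terminus and should bond to the β‑carbon, giving the 4‑allyloxycarbonyl cycloadduct F2. Pd(PPh3)4 and morpholine would free the α‑alkoxy acid F3, and photoredox hydrodecarboxylation (acridinium photocatalyst, catalytic diphenyl disulfide, blue light) would replace the carboxyl group by hydrogen and deliver 16.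

Step 11.
- What may go wrong: acid ionisation of the C2–O3 bond of ring D (a cyclic para‑alkoxybenzyl ether), leading to ring opening, elimination towards an arylidene lactone or epimerisation at C2; sluggish hydrolysis of the hindered pseudo‑ester.
- Fallback (sets out from 16, returns at 17): cleavage under basic instead of acidic conditions. LiOH (1.1 equiv) in THF–water at 0 °C would attack the lactone carbonyl; the hemiacetal alkoxide so formed expels menthol, and careful acidification to pH 3 recloses the cis aldehyde acid to 17. The time in base would be kept short to avoid epimerisation α to the aldehyde and loss of the aryl pivalate. No new compound is formed.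

Step 15.
- What may go wrong: closure with the aryl group endo, or acid equilibration of the exo centres (C6, and C2 of ring D) towards the mixed exo/endo series, which is of similar stability; ionisation of C2–O1 of ring C now that the ring A phenol is free.
- Fallback (sets out from 22, returns at 25): ring E is kept closed and C6 is never ionised. The C6 epimers of 22 are separated and the exo epimer, (1S,2S,5R,6S)‑lactone F4, is reduced with i‑Bu2AlH (CH2Cl2, −78 °C) to the lactol F5. Ionic reduction with Et3SiH and BF3·OEt2 at −78 °C removes the lactol hydroxyl at C8, which is not a stereocentre, and gives the tris‑pivalate furofuran F6. LiAlH4 then cleaves the three pivalates to 25. The endo epimer of 22 would still be taken through steps 14 and 15.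

Step 5.
- What may go wrong: slow coupling at the ortho‑alkoxy, electron‑rich iodide, with palladium‑carbene decomposition of the diazo ester taking over.
- Fallback (sets out from 7, returns at 9): coupling of 7 with the Reformatsky reagent BrZnCH2CO2Et (Pd2(dba)3, XPhos, THF, 50 °C) would give the ethyl arylacetate F7, and Regitz diazo transfer (4‑acetamidobenzenesulfonyl azide, DBU, MeCN) would convert F7 into 9.

## Further compounds

F1 | step 10 | (2S,3S)‑5‑formyl bis‑pivalate (ArP–CHO) | COc1cc([C@H]2Oc3c(OC)cc(C=O)cc3[C@H]2COC(=O)C(C)(C)C)ccc1OC(=O)C(C)(C)C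
F2 | step 10 | allyl (1S,2S,5R,6S)‑2‑ArP‑6‑menthyloxy‑8‑oxo‑3,7‑dioxabicyclo[3.3.0]octane‑4‑carboxylate, C4 unspecified | COc1cc([C@H]2Oc3c(OC)cc([C@H]4OC(C(=O)OCC=C)[C@H]5[C@@H]4C(=O)O[C@@H]5O[C@H]4C[C@@H](C)CC[C@@H]4C(C)C)cc3[C@H]2COC(=O)C(C)(C)C)ccc1OC(=O)C(C)(C)C
F3 | step 10 | 2‑ArP‑6‑menthyloxy‑8‑oxo‑3,7‑dioxabicyclo[3.3.0]octane‑4‑carboxylic acid, C4 unspecified | COc1cc([C@H]2Oc3c(OC)cc([C@H]4OC(C(=O)O)[C@H]5[C@@H]4C(=O)O[C@@H]5O[C@H]4C[C@@H](C)CC[C@@H]4C(C)C)cc3[C@H]2COC(=O)C(C)(C)C)ccc1OC(=O)C(C)(C)C
F0 | step 11 | none | none
F4 | step 15 | (1S,2S,5R,6S)‑2‑ArP‑6‑SyrP‑3,7‑dioxabicyclo[3.3.0]octan‑8‑one (6‑exo epimer of 22) | COc1cc([C@H]2Oc3c(OC)cc([C@H]4OC[C@H]5[C@@H]4C(=O)O[C@@H]5c4cc(OC)c(OC(=O)C(C)(C)C)c(OC)c4)cc3[C@H]2COC(=O)C(C)(C)C)ccc1OC(=O)C(C)(C)C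
F5 | step 15 | (1S,2S,5R,6S)‑2‑ArP‑6‑SyrP‑3,7‑dioxabicyclo[3.3.0]octan‑8‑ol (lactol, C8 unspecified) | COc1cc([C@H]2Oc3c(OC)cc([C@H]4OC[C@H]5[C@@H]4C(O)O[C@@H]5c4cc(OC)c(OC(=O)C(C)(C)C)c(OC)c4)cc3[C@H]2COC(=O)C(C)(C)C)ccc1OC(=O)C(C)(C)C
F6 | step 15 | (1R,2S,5R,6S)‑2‑ArP‑6‑SyrP‑3,7‑dioxabicyclo[3.3.0]octane (tris‑pivalate of 25) | COc1cc([C@H]2Oc3c(OC)cc([C@H]4OC[C@H]5[C@@H]4CO[C@@H]5c4cc(OC)c(OC(=O)C(C)(C)C)c(OC)c4)cc3[C@H]2COC(=O)C(C)(C)C)ccc1OC(=O)C(C)(C)C
F7 | step 5 | ethyl 2‑[5‑{bis[(trimethylsilyl)methoxy]methyl}‑3‑methoxy‑2‑({3‑methoxy‑4‑(pivaloyloxy)phenyl}methoxy)phenyl]acetate | COc1cc(COc2c(CC(=O)OCC)cc(C(OC[Si](C)(C)C)OC[Si](C)(C)C)cc2OC)ccc1OC(=O)C(C)(C)C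
A1 | alternative 1 | target protected as benzyl ethers of both phenols and tert‑butyldimethylsilyl ether of the primary alcohol | COc1cc([C@H]2Oc3c(OC)cc([C@H]4OC[C@H]5[C@@H]4CO[C@@H]5c4cc(OC)c(OCc5ccccc5)c(OC)c4)cc3[C@H]2CO[Si](C)(C)C(C)(C)C)ccc1OCc1ccccc1
A2 | alternative 1 | (E)‑3‑arylallyl ether of (R)‑(4‑benzyloxy‑3,5‑dimethoxyphenyl)(oxiran‑2‑yl)methanol, aryl = (2S,3S)‑2‑(4‑benzyloxy‑3‑methoxyphenyl)‑3‑[(tert‑butyldimethylsilyloxy)methyl]‑7‑methoxy‑2,3‑dihydrobenzofuran‑5‑yl; oxirane carbon unspecified | COc1cc([C@H]2Oc3c(OC)cc(/C=C/CO[C@@H](C4CO4)c4cc(OC)c(OCc5ccccc5)c(OC)c4)cc3[C@H]2CO[Si](C)(C)C(C)(C)C)ccc1OCc1ccccc1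
A3 | alternative 2 | (2S,3S)‑5‑bromo‑3‑[(tert‑butyldimethylsilyloxy)methyl]‑7‑methoxy‑2‑(3‑methoxy‑4‑tosyloxyphenyl)‑2,3‑dihydrobenzofuran (cis) | COc1cc([C@H]2Oc3c(OC)cc(Br)cc3[C@H]2CO[Si](C)(C)C(C)(C)C)ccc1OS(=O)(=O)c1ccc(C)cc1
A4 | alternative 2 | (1R,2S)‑2‑(5‑bromo‑2‑hydroxy‑3‑methoxyphenyl)‑3‑(tert‑butyldimethylsilyloxy)‑1‑(3‑methoxy‑4‑tosyloxyphenyl)propan‑1‑ol | COc1cc(Br)cc([C@@H](CO[Si](C)(C)C(C)(C)C)[C@@H](O)c2ccc(OS(=O)(=O)c3ccc(C)cc3)c(OC)c2)c1O
A5 | alternative 3 | (1R,5R,6S)‑6‑exo‑(4‑benzyloxy‑3,5‑dimethoxyphenyl)‑3,7‑dioxabicyclo[3.3.0]octan‑2‑one | O=C1OC[C@H]2[C@@H]1CO[C@@H]2c1cc(OC)c(OCc2ccccc2)c(OC)c1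
A6 | alternative 3 | 6‑(4‑benzyloxy‑3,5‑dimethoxyphenyl)‑1‑(hydroxymethyl)‑3‑oxabicyclo[3.1.0]hexan‑2‑one, aryl trans to the lactone CH2 | O=C1OC[C@@H]2[C@@H](c3cc(OC)c(OCc4ccccc4)c(OC)c3)[C@]12CO
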